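**Retrosynthetic overview** (labdane numbering: ring A = C1–C5 and C10, ring B = C5–C10, C17 = exocyclic CH2, C19 = ring carboxyl, C15 = chain carboxyl)
- Target: (4S,5R,9S,10R,13R)-13-hydroxylabd-8(17)-ene-15,19-dioic acid.
- Enabling feature: C3–C4 of ring A is a methacrylate unit (a CH2 next to a quaternary carbon bearing CH3 and CO2H) lying between C2 and C5; C5=C10 and C8=C9 map onto the two trisubstituted alkenes of an (E,E)-farnesyl chain and C17 onto its methyl.
- Key disconnection: C2–C3 by conjugate addition, then C4–C5 by oxidative (polarity-reversed) radical closure of the resulting ester enolate, with C9–C10 and the C8=C17 alkene formed in the same pot. Ring A forms first, ring B second.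
- Precursors: acyclic homoallylic iodide 9 from (2E,6E)-farnesol (C13 set by Sharpless epoxidation and hydride opening; C2 added at the terminal (E)-methyl) and the chiral methacrylate 12.
- Endgame: reductive release of C19 with recovery of the auxiliary, diol unmasking, double oxidation to the diacid.

Key step: step 9

Assumption: the (1R,2S,5R)-phenylmenthyl ester is taken to bias the ring closure toward the 4S,5R,9S,10R series; this sense cannot be predicted with confidence, the wrong ring-diastereomer is removed by chromatography, and the enantiomeric auxiliary would be used if the sense proved opposite.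

**Route**

Step 1
Reactants: 1 (2E,6E)-farnesol
Product: 2 [(2R,3R)-3-[(3E)-4,8-dimethylnona-3,7-dien-1-yl]-3-methyloxiran-2-yl]methanol
Conditions: Ti(OiPr)4, D-(−)-diethyl tartrate, t-BuOOH, 4 Å MS, CH2Cl2, −20 °C
Reagents that add atoms: tert-butyl hydroperoxide CC(C)(C)OO
Why: Sharpless asymmetric epoxidation acts only on the allylic-alcohol alkene, and the D-tartrate ligand delivers oxygen to the face that gives the (2R,3R)-epoxide, which fixes C13 of the target.

Step 2
Reactants: 2 [(2R,3R)-3-[(3E)-4,8-dimethylnona-3,7-dien-1-yl]-3-methyloxiran-2-yl]methanol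
Product: 3 (3R,6E)-3,7,11-trimethyldodeca-6,10-diene-1,3-diol
Conditions: NaAlH2(OCH2CH2OMe)2, THF, 0 °C to rt
Reagents that add atoms: none
Why: Alkoxide-directed hydride opening of the 2,3-epoxy alcohol delivers hydride to C2 and leaves the tertiary C–O bond untouched, so the 1,3-diol keeps the R configuration.

Step 3
Reactants: 3 (3R,6E)-3,7,11-trimethyldodeca-6,10-diene-1,3-diol
Product: 4 (4R)-4-[(3E)-4,8-dimethylnona-3,7-dien-1-yl]-2,2,4-trimethyl-1,3-dioxane
Conditions: 2,2-dimethoxypropane, PPTS (cat.), CH2Cl2, rt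
Reagents that add atoms: 2,2-dimethoxypropane COC(C)(C)OC
Why: Acid-catalysed transacetalisation closes the six-membered acetonide, which masks both hydroxyls for the organometallic key step.

Step 4
Reactants: 4 (4R)-4-[(3E)-4,8-dimethylnona-3,7-dien-1-yl]-2,2,4-trimethyl-1,3-dioxane
Product: 5 (2E,6E)-2,6-dimethyl-9-[(4R)-2,2,4-trimethyl-1,3-dioxan-4-yl]nona-2,6-dien-1-ol
Conditions: SeO2 (cat.), t-BuOOH, CH2Cl2, 0 °C to rt
Reagents that add atoms: tert-butyl hydroperoxide CC(C)(C)OO; selenium dioxide O=[Se]=O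
Why: SeO2 allylic oxidation (ene reaction then [2,3]-shift) should favour the (E)-methyl of the terminal, least hindered trisubstituted alkene of a polyprenyl chain.

Step 5
Reactants: 5 (2E,6E)-2,6-dimethyl-9-[(4R)-2,2,4-trimethyl-1,3-dioxan-4-yl]nona-2,6-dien-1-ol
Product: 6 (2E,6E)-2,6-dimethyl-9-[(4R)-2,2,4-trimethyl-1,3-dioxan-4-yl]nona-2,6-dienal
Conditions: MnO2, CH2Cl2, rt
Reagents that add atoms: none
Why: MnO2 oxidation is specific for the allylic alcohol and should keep the E geometry.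

Step 6
Reactants: 6 (2E,6E)-2,6-dimethyl-9-[(4R)-2,2,4-trimethyl-1,3-dioxan-4-yl]nona-2,6-dienal
Product: 7 (4R)-4-[(3E,7E)-4,8-dimethyldeca-3,7,9-trien-1-yl]-2,2,4-trimethyl-1,3-dioxane
Conditions: Ph3PCH3Br, KOtBu, THF, 0 °C
Reagents that add atoms: methyltriphenylphosphonium bromide C[P+](c1ccccc1)(c1ccccc1)c1ccccc1.[Br-]
Why: Wittig methylenation of the enal adds C2 as a terminal vinyl group without touching the trisubstituted alkenes.

Step 7
Reactants: 7 (4R)-4-[(3E,7E)-4,8-dimethyldeca-3,7,9-trien-1-yl]-2,2,4-trimethyl-1,3-dioxane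
Product: 9 (4R)-4-[(3E,7E)-10-iodo-4,8-dimethyldeca-3,7-dien-1-yl]-2,2,4-trimethyl-1,3-dioxane, via B-alkyldisiamylborane 8 (not isolated)
Conditions: Sia2BH (from BH3·THF and 2-methyl-2-butene), THF, 0 °C; then NaOMe, I2, MeOH, 0 °C
Reagents that add atoms: iodine II
Why: Anti-Markovnikov hydroboration with a hindered dialkylborane should take place only at the monosubstituted vinyl terminus, and base-induced iodinolysis of the primary C–B bond then gives the homoallylic iodide.

Step 8
Reactants: 10 (1R,2S,5R)-5-methyl-2-(2-phenylpropan-2-yl)cyclohexan-1-ol [(−)-8-phenylmenthol]; 11 methacryloyl chloride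
Product: 12 (1R,2S,5R)-5-methyl-2-(2-phenylpropan-2-yl)cyclohexyl 2-methylprop-2-enoate
Conditions: Et3N, DMAP (cat.), CH2Cl2, 0 °C to rt
Reagents that add atoms: none
Why: DMAP-catalysed acylation of the secondary alcohol gives the bulky chiral methacrylate that serves as the two-carbon C3–C4 unit.

Step 9
Reactants: 9 (4R)-4-[(3E,7E)-10-iodo-4,8-dimethyldeca-3,7-dien-1-yl]-2,2,4-trimethyl-1,3-dioxane; 12 (1R,2S,5R)-5-methyl-2-(2-phenylpropan-2-yl)cyclohexyl 2-methylprop-2-enoate
Product: 15 (1R,2S,5R)-8-phenylmenthyl (4S,5R,9S,10R,13R)-13,15-(propane-2,2-diyldioxy)labd-8(17)-en-19-oate, via Grignard reagent 13 (not isolated), via magnesium ester enolate 14 (not isolated)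
Conditions: Mg, Et2O, rt; CuBr·SMe2 (10 mol%), 12 (0.9 equiv, slow addition), THF, −40 °C; then PhMe, Cu(O2CCH(Et)C4H9)2 (3 equiv), −78 °C to rt
Reagents that add atoms: none
Why: Proposed new method: Copper-catalysed 1,4-addition of Grignard reagent 13 to the hindered methacrylate 12 forms C2–C3 and the magnesium ester enolate 14, and single-electron oxidation of 14 by the divalent copper carboxylate reverses the polarity of C4 to an electrophilic tertiary α-ester radical; the closest known reaction types are the tandem conjugate addition–enolate oxidation–radical cyclization of ester enolates and the Mn(OAc)3/Cu(OAc)2 oxidative polyene cyclization of 2-methyl-3-oxo esters. The C4 radical closes ring A by 6-endo-trig attack on C5 of the C5=C10 alkene (5-exo attack would have to form a bond to the methyl-bearing C10), and the tertiary C10 radical so formed closes ring B by a second 6-endo-trig attack on C9 of the C8=C9 alkene. The tertiary C8 radical is then taken up by a second equivalent of the copper carboxylate, and the alkylcopper species loses a hydrogen from the unhindered C17 methyl by syn β-hydride elimination, which gives the exocyclic C8=C17 alkene. Chair–chair folding of the (E,E)-diene fixes H5 anti to the C10 methyl and the C9 chain equatorial, and at C4 the flat alkoxycarbonyl group is expected to take the pseudo-axial position and the methyl the equatorial one, as in the keto ester precedent, so that C19 ends cis to C20. The absolute sense of folding is biased by the phenylmenthyl ester, whose aryl group lies over one face of the conjugated radical, and is secured by chromatography, because the product of opposite ring configuration is a diastereomer that differs at the carbon next to the ester. The step needs 1,4- over 1,2-addition and no oligomerisation (bulky ester added slowly to excess reagent with CuBr·SMe2), cyclisation faster than copper oxidation or hydrogen abstraction at the C10 radical (no acceptor is left at the radical stage and toluene is a poor hydrogen donor) and an inert acetonide, all of which the substrate and conditions should provide.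

Step 10
Reactants: 15 (1R,2S,5R)-8-phenylmenthyl (4S,5R,9S,10R,13R)-13,15-(propane-2,2-diyldioxy)labd-8(17)-en-19-oate
Product: 17 (4S,5R,9S,10R,13R)-labd-8(17)-ene-13,15,19-triol, via acetonide alcohol 16 (not isolated)
Conditions: LiAlH4, THF, 0 °C to reflux; then PPTS, MeOH, rt
Reagents that add atoms: none
Why: Hydride reduction should cleave the doubly hindered ester where hydrolysis would not and returns the auxiliary, and mild acetal methanolysis then frees the 1,3-diol without touching the exocyclic alkene.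

Step 11
Reactants: 17 (4S,5R,9S,10R,13R)-labd-8(17)-ene-13,15,19-triol
Product: 18 (4S,5R,9S,10R,13R)-13-hydroxylabd-8(17)-ene-15,19-dial
Conditions: Dess–Martin periodinane, NaHCO3, CH2Cl2, 0 °C to rt
Reagents that add atoms: none
Why: Buffered Dess–Martin oxidation converts both primary alcohols to aldehydes while the tertiary alcohol cannot react; the crude dialdehyde is used at once.

Step 12
Reactants: 18 (4S,5R,9S,10R,13R)-13-hydroxylabd-8(17)-ene-15,19-dial
Product: 19 (4S,5R,9S,10R,13R)-13-hydroxylabd-8(17)-ene-15,19-dioic acid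
Conditions: NaClO2, NaH2PO4, 2-methyl-2-butene, t-BuOH/H2O, 0 °C to rt
Reagents that add atoms: sodium chlorite [Na+].[O-]Cl=O
Why: Pinnick oxidation with a hypochlorite scavenger should take both aldehydes, including the neopentyl one, to the acids without attacking the 1,1-disubstituted alkene or the tertiary alcohol.

**Compound list**
1 | (2E,6E)-farnesol | CC(C)=CCC/C(C)=C/CC/C(C)=C/CO | starting material
2 | [(2R,3R)-3-[(3E)-4,8-dimethylnona-3,7-dien-1-yl]-3-methyloxiran-2-yl]methanol | OC[C@H]1O[C@]1(C)CC/C=C(\C)CCC=C(C)C | intermediate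
3 | (3R,6E)-3,7,11-trimethyldodeca-6,10-diene-1,3-diol | CC(C)=CCC/C(C)=C/CC[C@@](C)(O)CCO | intermediate
4 | (4R)-4-[(3E)-4,8-dimethylnona-3,7-dien-1-yl]-2,2,4-trimethyl-1,3-dioxane | CC(C)=CCC/C(C)=C/CC[C@]1(C)CCOC(C)(C)O1 | intermediate
5 | (2E,6E)-2,6-dimethyl-9-[(4R)-2,2,4-trimethyl-1,3-dioxan-4-yl]nona-2,6-dien-1-ol | OC/C(C)=C/CC/C(C)=C/CC[C@]1(C)CCOC(C)(C)O1 | intermediate
6 | (2E,6E)-2,6-dimethyl-9-[(4R)-2,2,4-trimethyl-1,3-dioxan-4-yl]nona-2,6-dienal | O=C/C(C)=C/CC/C(C)=C/CC[C@]1(C)CCOC(C)(C)O1 | intermediate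
7 | (4R)-4-[(3E,7E)-4,8-dimethyldeca-3,7,9-trien-1-yl]-2,2,4-trimethyl-1,3-dioxane | C=C/C(C)=C/CC/C(C)=C/CC[C@]1(C)CCOC(C)(C)O1 | intermediate
8 | [(3E,7E)-3,7-dimethyl-10-[(4R)-2,2,4-trimethyl-1,3-dioxan-4-yl]deca-3,7-dien-1-yl]bis(3-methylbutan-2-yl)borane | CC(C)C(C)B(CC/C(C)=C/CC/C(C)=C/CC[C@]1(C)CCOC(C)(C)O1)C(C)C(C)C | intermediate
9 | (4R)-4-[(3E,7E)-10-iodo-4,8-dimethyldeca-3,7-dien-1-yl]-2,2,4-trimethyl-1,3-dioxane | ICC/C(C)=C/CC/C(C)=C/CC[C@]1(C)CCOC(C)(C)O1 | intermediate
10 | (1R,2S,5R)-5-methyl-2-(2-phenylpropan-2-yl)cyclohexan-1-ol [(−)-8-phenylmenthol] | C[C@@H]1CC[C@H]([C@@H](C1)O)C(C)(C)c1ccccc1 | starting material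
11 | methacryloyl chloride | C=C(C)C(Cl)=O | starting material
12 | (1R,2S,5R)-5-methyl-2-(2-phenylpropan-2-yl)cyclohexyl 2-methylprop-2-enoate | C=C(C)C(=O)O[C@@H]1C[C@H](C)CC[C@H]1C(C)(C)c1ccccc1 | intermediate
13 | [(3E,7E)-3,7-dimethyl-10-[(4R)-2,2,4-trimethyl-1,3-dioxan-4-yl]deca-3,7-dien-1-yl]magnesium iodide | I[Mg]CC/C(C)=C/CC/C(C)=C/CC[C@]1(C)CCOC(C)(C)O1 | intermediate
14 | iodomagnesium enolate of (1R,2S,5R)-8-phenylmenthyl (6E,10E)-2,6,10-trimethyl-13-[(4R)-2,2,4-trimethyl-1,3-dioxan-4-yl]trideca-6,10-dienoate | I[Mg]OC(O[C@@H]1C[C@H](C)CC[C@H]1C(C)(C)c1ccccc1)=C(C)CCC/C(C)=C/CC/C(C)=C/CC[C@]2(C)CCOC(C)(C)O2 | intermediate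
15 | (1R,2S,5R)-8-phenylmenthyl (4S,5R,9S,10R,13R)-13,15-(propane-2,2-diyldioxy)labd-8(17)-en-19-oate | C=C1CC[C@@H]2[C@](C)(CCC[C@]2(C)C(=O)O[C@@H]4C[C@H](C)CC[C@H]4C(C)(C)c4ccccc4)[C@H]1CC[C@]3(C)CCOC(C)(C)O3 | intermediate
16 | (4S,5R,9S,10R,13R)-13,15-(propane-2,2-diyldioxy)labd-8(17)-en-19-ol | C=C1CC[C@@H]2[C@](C)(CCC[C@]2(C)CO)[C@H]1CC[C@]3(C)CCOC(C)(C)O3 | intermediate
17 | (4S,5R,9S,10R,13R)-labd-8(17)-ene-13,15,19-triol | C=C1CC[C@@H]2[C@](C)(CCC[C@]2(C)CO)[C@H]1CC[C@@](C)(O)CCO | intermediate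
18 | (4S,5R,9S,10R,13R)-13-hydroxylabd-8(17)-ene-15,19-dial | C=C1CC[C@@H]2[C@](C)(CCC[C@]2(C)C=O)[C@H]1CC[C@@](C)(O)CC=O | intermediate
19 | (4S,5R,9S,10R,13R)-13-hydroxylabd-8(17)-ene-15,19-dioic acid (CNP0126190.2) | C=C1CC[C@@H]2[C@](C)(CCC[C@]2(C)C(=O)O)[C@H]1CC[C@@](C)(O)CC(=O)O | target

**Step count and risks**

Total step count: 12. Longest linear sequence: 11 steps (steps 1–7 and 9–12).

Steps most likely to fail:

1. Step 9. The tertiary C10 radical may be oxidised by copper or pick up hydrogen before ring B closes, which would give monocyclic dienes. The auxiliary may give little face selection, and the copper elimination may give ring-alkene isomers beside the exocyclic one. Fallback with known chemistry: the two rings would be closed by the Mn(OAc)3/Cu(OAc)2 oxidative cyclization of a phenylmenthyl 2-methyl-3-oxo ester, where the keto and ester carbonyls bind the metal together and the auxiliary is known to control the face. It sets out from allylic alcohol 5, which is converted (MsCl, Et3N; then LiBr, THF) into (4R)-4-[(3E,7E)-9-bromo-4,8-dimethylnona-3,7-dien-1-yl]-2,2,4-trimethyl-1,3-dioxane F1. The dianion (NaH, then n-BuLi, THF, 0 °C) of (1R,2S,5R)-8-phenylmenthyl 2-methyl-3-oxobutanoate F2, made from 10 and methyl 2-methyl-3-oxobutanoate (DMAP, PhMe, reflux), is alkylated at its terminal carbon by F1 to give (1R,2S,5R)-8-phenylmenthyl (6E,10E)-2,6,10-trimethyl-3-oxo-13-[(4R)-2,2,4-trimethyl-1,3-dioxan-4-yl]trideca-6,10-dienoate F3. Mn(OAc)3·2H2O and Cu(OAc)2·H2O with Yb(OTf)3 in CF3CH2OH at 0 °C (buffered with NaOAc to spare the acetonide) would give the 3-oxo analogue of 15 with the same ring configuration F4. NaBH4 (MeOH, 0 °C) gives the 3-hydroxy analogue of 15 F5, NaH/CS2/MeI gives its S-methyl xanthate F6, and Bu3SnH/AIBN (PhMe, 80 °C; Barton–McCombie deoxygenation) removes the oxygen to give 15, where the route is rejoined.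

2. Step 4. The allylic oxidation may lose site selectivity (attack at the allylic positions of the internal alkene) or over-oxidise, and the acetal may suffer under the acidic selenium species. Fallback: the terminal alkene of 4 would be cleaved and rebuilt. NBS in aqueous THF at 0 °C gives the terminal bromohydrin (6E)-3-bromo-2,6-dimethyl-9-[(4R)-2,2,4-trimethyl-1,3-dioxan-4-yl]non-6-en-2-ol F7, and K2CO3 in MeOH closes it to (4R)-4-[(3E)-6-(3,3-dimethyloxiran-2-yl)-4-methylhex-3-en-1-yl]-2,2,4-trimethyl-1,3-dioxane F8. Brief treatment with H5IO6 (THF/Et2O, 0 °C) cleaves this to (4E)-4-methyl-7-[(4R)-2,2,4-trimethyl-1,3-dioxan-4-yl]hept-4-enal F9. An (E)-selective Wittig reaction of F9 with Ph3P=C(CH3)CHO (PhMe, reflux) gives enal 6, where the route is rejoined.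

3. Step 7. Hydroboration of the conjugated diene may stray (1,4-addition, or attack at a trisubstituted alkene), and the base-induced iodinolysis of the borane may be incomplete. Fallback: the extra carbon would be added by substitution instead of hydroboration, setting out from allylic alcohol 5. Corey–Kim chlorination (NCS, Me2S, CH2Cl2, −20 °C) gives (4R)-4-[(3E,7E)-9-chloro-4,8-dimethylnona-3,7-dien-1-yl]-2,2,4-trimethyl-1,3-dioxane F10. Coupling with (i-PrO)Me2SiCH2MgCl and Li2CuCl4 (cat.) in THF gives (4R)-4-[(3E,7E)-10-[dimethyl(propan-2-yloxy)silyl]-4,8-dimethyldeca-3,7-dien-1-yl]-2,2,4-trimethyl-1,3-dioxane F11. Tamao–Fleming oxidation (H2O2, KF, KHCO3, THF/MeOH) gives (3E,7E)-3,7-dimethyl-10-[(4R)-2,2,4-trimethyl-1,3-dioxan-4-yl]deca-3,7-dien-1-ol F12, and Appel iodination (I2, PPh3, imidazole) gives iodide 9, where the route is rejoined.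

Further compounds
F1 | step 9 | (4R)-4-[(3E,7E)-9-bromo-4,8-dimethylnona-3,7-dien-1-yl]-2,2,4-trimethyl-1,3-dioxane | BrC/C(C)=C/CC/C(C)=C/CC[C@]1(C)CCOC(C)(C)O1
F2 | step 9 | (1R,2S,5R)-8-phenylmenthyl 2-methyl-3-oxobutanoate | CC(=O)C(C)C(=O)O[C@@H]1C[C@H](C)CC[C@H]1C(C)(C)c1ccccc1
F3 | step 9 | (1R,2S,5R)-8-phenylmenthyl (6E,10E)-2,6,10-trimethyl-3-oxo-13-[(4R)-2,2,4-trimethyl-1,3-dioxan-4-yl]trideca-6,10-dienoate | CC(C(=O)CC/C(C)=C/CC/C(C)=C/CC[C@]1(C)CCOC(C)(C)O1)C(=O)O[C@@H]2C[C@H](C)CC[C@H]2C(C)(C)c2ccccc2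
F4 | step 9 | 3-oxo analogue of 15 with the same ring configuration | C=C1CC[C@@H]2[C@](C)(CCC(=O)[C@]2(C)C(=O)O[C@@H]4C[C@H](C)CC[C@H]4C(C)(C)c4ccccc4)[C@H]1CC[C@]3(C)CCOC(C)(C)O3
F5 | step 9 | 3-hydroxy analogue of 15 | C=C1CC[C@@H]2[C@](C)(CCC(O)[C@]2(C)C(=O)O[C@@H]4C[C@H](C)CC[C@H]4C(C)(C)c4ccccc4)[C@H]1CC[C@]3(C)CCOC(C)(C)O3
F6 | step 9 | S-methyl xanthate of the 3-hydroxy analogue of 15 | C=C1CC[C@@H]2[C@](C)(CCC(OC(=S)SC)[C@]2(C)C(=O)O[C@@H]4C[C@H](C)CC[C@H]4C(C)(C)c4ccccc4)[C@H]1CC[C@]3(C)CCOC(C)(C)O3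
F7 | step 4 | (6E)-3-bromo-2,6-dimethyl-9-[(4R)-2,2,4-trimethyl-1,3-dioxan-4-yl]non-6-en-2-ol | CC(C)(O)C(Br)CC/C(C)=C/CC[C@]1(C)CCOC(C)(C)O1
F8 | step 4 | (4R)-4-[(3E)-6-(3,3-dimethyloxiran-2-yl)-4-methylhex-3-en-1-yl]-2,2,4-trimethyl-1,3-dioxane | CC1(C)OC1CC/C(C)=C/CC[C@]2(C)CCOC(C)(C)O2
F9 | step 4 | (4E)-4-methyl-7-[(4R)-2,2,4-trimethyl-1,3-dioxan-4-yl]hept-4-enal | O=CCC/C(C)=C/CC[C@]1(C)CCOC(C)(C)O1
F10 | step 7 | (4R)-4-[(3E,7E)-9-chloro-4,8-dimethylnona-3,7-dien-1-yl]-2,2,4-trimethyl-1,3-dioxane | ClC/C(C)=C/CC/C(C)=C/CC[C@]1(C)CCOC(C)(C)O1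
F11 | step 7 | (4R)-4-[(3E,7E)-10-[dimethyl(propan-2-yloxy)silyl]-4,8-dimethyldeca-3,7-dien-1-yl]-2,2,4-trimethyl-1,3-dioxane | CC(C)O[Si](C)(C)CC/C(C)=C/CC/C(C)=C/CC[C@]1(C)CCOC(C)(C)O1
F12 | step 7 | (3E,7E)-3,7-dimethyl-10-[(4R)-2,2,4-trimethyl-1,3-dioxan-4-yl]deca-3,7-dien-1-ol | OCC/C(C)=C/CC/C(C)=C/CC[C@]1(C)CCOC(C)(C)O1
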